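The ester bond is cut first, giving (−)-drimenol and caffeic acid, and C11 is then removed from drimenol, which leads back to a bicyclic dienone. Everything rests on the C1–C10 bond. Ring B (C5–C10), with oxygen on C9, methyl C12 on C8 and methyl C15 on C10, is a masked 2,6-dimethylphenol whose meta carbon C5 carries C4 and the chain C3–C2–C1. The precursor is thus 3-(5-bromo-2-methylpentan-2-yl)-2,6-dimethylphenol. Its phenoxide, paired with a chiral ammonium ion, attacks the bromide through C10: one operation closes ring A, dearomatises ring B, sets quaternary C10 and leaves the C9 carbonyl and the C7=C8 methyl alkene ready for use.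

Key step: step 7

Remarks on the chemistry (drimane numbering throughout):
- Precedent does not show which phenoxide face a given cinchona salt shields. The choice between the pseudoenantiomeric cinchonidinium and cinchoninium salts is fixed in a first screen.
- C6 (para to the phenol oxygen) is bonded to C5 and lies within reach of the tether. No blocking group is placed there, because any substituent on C6 would squeeze the tert-alkyl group between two ortho substituents and cancel the conformational bias on which C10 selectivity rests.

Step 1
Reactants: 1 methyl 3-methoxy-2-methylbenzoate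
Product: 3 2-(3-methoxy-2-methylphenyl)propan-2-ol, via aryl methyl ketone 2 (not isolated)
Conditions: MeMgBr (3 equiv), THF, 0 °C to rt; H2O
Reagents that add atoms: methylmagnesium bromide, C[Mg]Br
Why: Double Grignard addition to an ester, in which ketone 2 released by the first addition is more electrophilic than 1 and is consumed at once, and a single ortho methyl group does not block the carbonyl carbon.

Step 2
Reactants: 3 2-(3-methoxy-2-methylphenyl)propan-2-ol; 4 allyltrimethylsilane
Product: 5 1-methoxy-2-methyl-3-(2-methylpent-4-en-2-yl)benzene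
Conditions: 4 (1.5 equiv), InCl3 (5 mol %), ClCH2CH2Cl, rt to 50 °C
Reagents that add atoms: none
Why: Hosomi–Sakurai-type SN1 allylation, in which InCl3 ionises the tertiary benzylic alcohol to a cumyl-type cation that the allylsilane traps irreversibly at its γ-carbon (proton loss to the styrene is reversible), which builds quaternary C4 with both methyl groups and brings in C3, C2 and C1.

Step 3
Reactants: 5 1-methoxy-2-methyl-3-(2-methylpent-4-en-2-yl)benzene
Product: 7 2-methoxy-1,3-dimethyl-4-(2-methylpent-4-en-2-yl)benzene, via aryllithium 6 (not isolated)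
Conditions: n-BuLi (1.3 equiv), TMEDA (1.3 equiv), Et2O, 0 °C to rt; MeI (1.5 equiv), −78 °C to rt
Reagents that add atoms: iodomethane, CI
Why: Directed ortho-metalation, in which the methoxy group guides n-BuLi·TMEDA to the only free ortho C–H (the future C8), ring lithiation being the normal course for 2-alkylanisoles without superbases and faster than allylic metalation of the neopentyl-type CH2, and MeI then methylates aryllithium 6 to install C12.

Step 4
Reactants: 7 2-methoxy-1,3-dimethyl-4-(2-methylpent-4-en-2-yl)benzene
Product: 9 4-(3-methoxy-2,4-dimethylphenyl)-4-methylpentan-1-ol, via B-alkyl-9-BBN 8 (not isolated)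
Conditions: 9-BBN (1.2 equiv), THF, 0 °C to rt; NaOH aq, H2O2, 0 °C to rt
Reagents that add atoms: hydrogen peroxide, OO
Why: Hydroboration–oxidation, in which 9-BBN places boron on the terminal carbon of the monosubstituted alkene for steric reasons and alkaline peroxide replaces boron by hydroxyl without touching the arene.

Step 5
Reactants: 9 4-(3-methoxy-2,4-dimethylphenyl)-4-methylpentan-1-ol
Product: 10 1-(5-bromo-2-methylpentan-2-yl)-3-methoxy-2,4-dimethylbenzene
Conditions: CBr4 (1.2 equiv), PPh3 (1.25 equiv), CH2Cl2, 0 °C
Reagents that add atoms: tetrabromomethane, BrC(Br)(Br)Br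
Why: Appel reaction, in which bromide displaces the alkoxyphosphonium group of the unhindered primary alcohol by SN2 under neutral conditions that leave the aryl ether alone.

Step 6
Reactants: 10 1-(5-bromo-2-methylpentan-2-yl)-3-methoxy-2,4-dimethylbenzene
Product: 11 3-(5-bromo-2-methylpentan-2-yl)-2,6-dimethylphenol
Conditions: BBr3 (1.5 equiv), CH2Cl2, −78 to 0 °C; H2O
Reagents that add atoms: none
Why: Lewis-acid cleavage of an aryl methyl ether, in which BBr3 binds the ether oxygen, bromide removes the methyl group by SN2 and hydrolysis of the aryloxyborane frees the phenol, while the primary bromide is inert at this temperature.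

Step 7
Reactants: 11 3-(5-bromo-2-methylpentan-2-yl)-2,6-dimethylphenol
Product: 13 (10S)-11-nor-drima-5,7-dien-9-one, via potassium phenoxide 12 (not isolated)
Conditions: powdered KOH (5 equiv), N-[4-(trifluoromethyl)benzyl]cinchonidinium or -cinchoninium bromide (10 mol %, the appropriate pseudoenantiomer for 10S), toluene (0.01 M), 0 °C, argon, exclusion of light
Reagents that add atoms: none
Why: Proposed new method: KOH deprotonates 11 at the solid surface, the chiral ammonium cation takes phenoxide 12 into toluene as a contact ion pair, and the methyl-bearing ortho carbon C10 displaces bromide from C1 (SN2), which turns ring B into a 6,6-disubstituted cyclohexa-2,4-dienone that has no acidic hydrogen and cannot rearomatise. The closest known reaction types are the racemic base-induced ortho-alkylative dearomatisation of phenols (Ar2-6 phenoxide participation) and the cinchona phase-transfer C-alkylation of indanone and glycine imine enolates. Ring A closes in the 6-exo-tet mode, assisted by the gem-dialkyl effect of C4. The one new stereocentre, C10, is controlled only by the catalyst: its hydroxyl group is meant to hydrogen-bond to the phenoxide oxygen while the quinoline and benzyl groups cover one face of ring B, so that C1 enters from the α face and C15 ends up β (10S). The selectivity needed is C10 over C6, because the para carbon C6 is also bonded to C5 and could close the same kind of six-membered ring and then rearomatise; the substrate secures it through the gearing of the tert-alkyl group, since closure at C6 would turn a C4 methyl group almost into the ring plane against C15 (peri strain) whereas closure at C10 turns it toward H6, and in toluene the leaving bromide has to stay close to the cation held at oxygen, which is possible only above the ortho carbon. Closure through oxygen would mean an eight-membered ether, and high dilution suppresses intermolecular etherification.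

Step 8
Reactants: 13 (10S)-11-nor-drima-5,7-dien-9-one
Product: 16 (5S,10S)-11-nor-drim-7-en-9-one, via lithium dienolate 14 (not isolated), via Δ6 β,γ-enone 15 (not isolated)
Conditions: Li (2.2 equiv), t-BuOH (1.0 equiv), NH3/THF, −78 °C; NH4Cl; then NaOMe (0.2 equiv), MeOH, rt
Reagents that add atoms: none
Why: Dissolving-metal 1,6-reduction of a linearly conjugated dienone, in which two electrons and one proton convert 13 into dienolate 14, the proton entering the δ-carbon C5 axially from the α face (away from the axial methyl groups on C10 and C4 and toward the more stable trans-decalin), and catalytic base then moves the alkene of the quench product 15 into conjugation at C7=C8.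

Step 9
Reactants: 16 (5S,10S)-11-nor-drim-7-en-9-one
Product: 17 drima-7,9(11)-diene
Conditions: MePPh3Br (4 equiv), KOtBu (3.8 equiv), toluene, rt then 90 °C
Reagents that add atoms: methyltriphenylphosphonium bromide, C[P+](c1ccccc1)(c1ccccc1)c1ccccc1.[Br-]
Why: Wittig methylenation, in which the small non-stabilised ylide, used in excess and with heating as is usual for hindered ketones, adds 1,2 to the C9 carbonyl group (C10 bears no hydrogen and reversible γ-deprotonation at C6 touches no stereocentre) and the oxaphosphetane collapses to the C9=C11 bond.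

Step 10
Reactants: 17 drima-7,9(11)-diene
Product: 19 (−)-drimenol, via B-drimenyl-9-BBN 18 (not isolated)
Conditions: 9-BBN (1.5 equiv), THF, rt to 50 °C; NaOH aq, H2O2, 0 °C
Reagents that add atoms: hydrogen peroxide, OO
Why: Hydroboration–oxidation, in which 9-BBN prefers the 1,1-disubstituted C9=C11 bond to the trisubstituted C7=C8 bond, boron goes to C11, and hydrogen reaches C9 from the α face opposite to the axial C15 methyl group on the neighbouring C10, which sets 9α-H (9S) with the CH2OH group equatorial.

Step 11
Reactants: 20 caffeic acid
Product: 22 (E)-3-[3,4-bis(tert-butyldimethylsilyloxy)phenyl]acrylic acid, via tris-TBS caffeate 21 (not isolated)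
Conditions: TBSCl (3.5 equiv), imidazole (7 equiv), DMF, rt; then AcOH/THF/H2O, rt
Reagents that add atoms: tert-butyldimethylsilyl chloride, CC(C)(C)[Si](C)(C)Cl
Why: Silyl protection, in which TBSCl/imidazole silylates both phenols and the acid, and aqueous acetic acid then hydrolyses only the far more labile silyl ester of 21.

Step 12
Reactants: 19 (−)-drimenol; 22 (E)-3-[3,4-bis(tert-butyldimethylsilyloxy)phenyl]acrylic acid
Product: 23 drimenyl (E)-3-[3,4-bis(tert-butyldimethylsilyloxy)phenyl]acrylate
Conditions: DCC (1.3 equiv), DMAP (0.2 equiv), CH2Cl2, 0 °C to rt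
Reagents that add atoms: none
Why: Steglich esterification, in which DCC activates acid 22 and DMAP passes the acyl group to the β-branched primary alcohol, with no stereocentre or alkene geometry involved.

Step 13
Reactants: 23 drimenyl (E)-3-[3,4-bis(tert-butyldimethylsilyloxy)phenyl]acrylate
Product: 24 drimenyl caffeate (CNP0265201.1)
Conditions: Bu4NF (2.2 equiv), AcOH (2.2 equiv), THF, 0 °C
Reagents that add atoms: none
Why: Fluoride desilylation, in which the aryl silyl ethers are cleaved rapidly and acetic acid buffers the catecholate so that the ester, the E-alkene, the C7=C8 bond and the catechol survive.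

Compound list
1 | methyl 3-methoxy-2-methylbenzoate | COC(=O)c1cccc(OC)c1C | starting material
2 | 1-(3-methoxy-2-methylphenyl)ethan-1-one | CC(=O)c1cccc(OC)c1C | intermediate
3 | 2-(3-methoxy-2-methylphenyl)propan-2-ol | CC(C)(O)c1cccc(OC)c1C | intermediate
4 | allyltrimethylsilane | C=CC[Si](C)(C)C | starting material
5 | 1-methoxy-2-methyl-3-(2-methylpent-4-en-2-yl)benzene | C=CCC(C)(C)c1cccc(OC)c1C | intermediate
6 | [2-methoxy-3-methyl-4-(2-methylpent-4-en-2-yl)phenyl]lithium | [Li]c1ccc(C(C)(C)CC=C)c(C)c1OC | intermediate
7 | 2-methoxy-1,3-dimethyl-4-(2-methylpent-4-en-2-yl)benzene | COc1c(C)ccc(C(C)(C)CC=C)c1C | intermediate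
8 | 9-[4-(3-methoxy-2,4-dimethylphenyl)-4-methylpentyl]-9-borabicyclo[3.3.1]nonane | COc1c(C)ccc(C(C)(C)CCCB2C3CCCC2CCC3)c1C | intermediate
9 | 4-(3-methoxy-2,4-dimethylphenyl)-4-methylpentan-1-ol | COc1c(C)ccc(C(C)(C)CCCO)c1C | intermediate
10 | 1-(5-bromo-2-methylpentan-2-yl)-3-methoxy-2,4-dimethylbenzene | COc1c(C)ccc(C(C)(C)CCCBr)c1C | intermediate
11 | 3-(5-bromo-2-methylpentan-2-yl)-2,6-dimethylphenol (key-step precursor) | Cc1ccc(C(C)(C)CCCBr)c(C)c1O | intermediate
12 | potassium 3-(5-bromo-2-methylpentan-2-yl)-2,6-dimethylphenoxide (exchanged in solution for the chiral ammonium ion pair) | Cc1ccc(C(C)(C)CCCBr)c(C)c1[O-].[K+] | intermediate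
13 | (10S)-11-nor-drima-5,7-dien-9-one = (8aS)-2,5,5,8a-tetramethyl-6,7,8,8a-tetrahydronaphthalen-1(5H)-one (key-step product) | CC1=CC=C2C(C)(C)CCC[C@]2(C)C1=O | intermediate
14 | lithium (5S,10S)-11-nor-drima-6,8-dien-9-olate | CC=1C=C[C@H]2C(C)(C)CCC[C@]2(C)C=1[O-].[Li+] | intermediate
15 | (5S,10S)-11-nor-drim-6-en-9-one, both C8 epimers | CC1C=C[C@H]2C(C)(C)CCC[C@]2(C)C1=O | intermediate
16 | (5S,10S)-11-nor-drim-7-en-9-one = (4aS,8aS)-2,5,5,8a-tetramethyl-4a,5,6,7,8,8a-hexahydronaphthalen-1(4H)-one, trans-fused | CC1=CC[C@H]2C(C)(C)CCC[C@]2(C)C1=O | intermediate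
17 | drima-7,9(11)-diene = (4aS,8aS)-2,5,5,8a-tetramethyl-1-methylidene-1,4,4a,5,6,7,8,8a-octahydronaphthalene | CC1=CC[C@H]2C(C)(C)CCC[C@]2(C)C1=C | intermediate
18 | 9-(drim-7-en-11-yl)-9-borabicyclo[3.3.1]nonane, 9α-H | CC1=CC[C@H]2C(C)(C)CCC[C@]2(C)[C@H]1CB3C4CCCC3CCC4 | intermediate
19 | (−)-drimenol = [(1S,4aS,8aS)-2,5,5,8a-tetramethyl-1,4,4a,5,6,7,8,8a-octahydronaphthalen-1-yl]methanol | CC1=CC[C@H]2C(C)(C)CCC[C@]2(C)[C@H]1CO | intermediate
20 | caffeic acid | O=C(O)/C=C/c1ccc(O)c(O)c1 | starting material
21 | tert-butyldimethylsilyl (E)-3-[3,4-bis(tert-butyldimethylsilyloxy)phenyl]acrylate | CC(C)(C)[Si](C)(C)OC(=O)/C=C/c1ccc(O[Si](C)(C)C(C)(C)C)c(O[Si](C)(C)C(C)(C)C)c1 | intermediate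
22 | (E)-3-[3,4-bis(tert-butyldimethylsilyloxy)phenyl]acrylic acid | O=C(O)/C=C/c1ccc(O[Si](C)(C)C(C)(C)C)c(O[Si](C)(C)C(C)(C)C)c1 | intermediate
23 | drimenyl (E)-3-[3,4-bis(tert-butyldimethylsilyloxy)phenyl]acrylate | CC1=CC[C@H]2C(C)(C)CCC[C@]2(C)[C@H]1COC(=O)/C=C/c1ccc(O[Si](C)(C)C(C)(C)C)c(O[Si](C)(C)C(C)(C)C)c1 | intermediate
24 | drimenyl caffeate, (5S,9S,10S), E | CC1=CC[C@H]2C(C)(C)CCC[C@]2(C)[C@H]1COC(=O)/C=C/c1ccc(O)c(O)c1 | target

Total step count: 13. Longest linear sequence: 12 (steps 1–10, 12 and 13). Step 11 is a one-step side branch.

Steps most likely to fail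

Step 7 (new method). The ion pair may discriminate the two phenoxide faces only weakly, and uncatalysed closure at the KOH surface would erode the selectivity further. The fallback is racemic closure followed by resolution, both known chemistry.
- It sets out from 11. KOtBu in t-BuOH/toluene at high dilution effects the achiral base-induced ortho-alkylative dearomatisation and should give racemic 11-nor-drima-5,7-dien-9-one F1.
- Preparative chromatography on a cellulose tris(3,5-dimethylphenylcarbamate) phase separates the enantiomers, and the S enantiomer re-enters the route as 13.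

Step 8. The reduced π system may be protonated at C7 instead of C5 (1,4- in place of 1,6-reduction), the proton may enter C5 from the β face, or reduction may run on past the enone. The fallback is stepwise saturation followed by re-oxidation.
- It sets out from 13. H2 (1 atm) over Pd/C in EtOAc should saturate only the accessible C7=C8 bond and give (10S)-11-nor-drim-5-en-9-one F2.
- Hydrogen-atom-transfer hydrogenation (Mn(dpm)3 cat., PhSiH3, t-BuOOH, i-PrOH) adds hydrogen to C6 and lets the tertiary C5 radical pick up hydrogen axially, which favours the trans-fused (5S,10S)-11-nor-driman-9-one F3.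
- TMSOTf/Et3N gives the only possible enol derivative, 9-(trimethylsilyloxy)-11-nor-drim-8-ene F4.
- Saegusa–Ito oxidation (Pd(OAc)2, MeCN) restores the C7=C8 bond and comes back to the route at 16.

Step 9. Shielding of the C9 carbonyl group by quaternary C10 and by C12 may slow ylide addition so much that γ-enolisation takes over. The fallback is a Peterson olefination.
- It sets out from 16. Me3SiCH2Li with CeCl3 in THF at −78 °C, a less basic carbon nucleophile, should add to C9 from the α face and give 9-(trimethylsilylmethyl)-11-nor-drim-7-en-9β-ol F5.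
- KH in THF triggers syn-elimination, which can only form the C9=C11 bond, and the route is rejoined at 17.

Further compounds
F1 | step 7 | racemic 11-nor-drima-5,7-dien-9-one | CC1=CC=C2C(C)(C)CCCC2(C)C1=O
F2 | step 8 | (10S)-11-nor-drim-5-en-9-one, both C8 epimers | CC1CC=C2C(C)(C)CCC[C@]2(C)C1=O
F3 | step 8 | (5S,10S)-11-nor-driman-9-one, trans-fused, both C8 epimers | CC1CC[C@H]2C(C)(C)CCC[C@]2(C)C1=O
F4 | step 8 | (5S,10S)-9-(trimethylsilyloxy)-11-nor-drim-8-ene | CC=1CC[C@H]2C(C)(C)CCC[C@]2(C)C=1O[Si](C)(C)C
F5 | step 9 | 9-(trimethylsilylmethyl)-11-nor-drim-7-en-9β-ol (C9 configuration of no consequence) | CC1=CC[C@H]2C(C)(C)CCC[C@]2(C)[C@]1(O)C[Si](C)(C)C
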